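**Retrosynthetic overview**
- Querciformolide D ⇐ desilylation of its 3,11-bis-silyl ether, made by relaying a C3-bound six-membered lactone to the C12-bound seven-membered lactone (base-mediated acyl shift with silyl trapping).
- Oxolane and six-membered lactone ⇐ one operation on a macrocyclic diene dihydroxy acid: double Shi epoxidation, then a carboxylate-triggered 6-exo/5-exo epoxide-opening cascade that sets C3, C4, C7 and C8.
- 11,12-Diol ⇐ hydroxyl-directed epoxidation and hydride opening of a 12-methylene-11-ol; 14-membered carbocycle ⇐ Nozaki–Hiyama–Kishi closure of C11–C12.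
- Seco chain ⇐ two isopropenyl-Grignard/Claisen iterations on the aldehyde obtained by ring-cleaving a C10-oxidised (R)-limonene, which supplies C1.
- Ring order: carbocycle, then oxolane and six-membered lactone together, then the seven-membered lactone.

Assumption: cembrane numbering is used for locants (C1 carries C15–C17, ring carbons C2–C14, methyls C18–C20); in it the target SMILES reads (1R,3S,4R,7S,8R,11R,12R).

**Route**

Step 1
Reactants: 1 (R)-(+)-limonene
Product: 4 (R)-2-(4-methylcyclohex-3-en-1-yl)prop-2-en-1-ol, via allyllithium 2 (not isolated), via allylboronate 3 (not isolated)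
Conditions: n-BuLi, TMEDA, hexane, 25 °C; B(OMe)3, THF, −78 °C; H2O2, aq. NaOH, 0 °C
Reagents that add atoms: hydrogen peroxide OO
Why: Kinetic allylic metalation of the isopropenyl methyl followed by borylation–oxidation gives the C16 alcohol; the C1 stereocentre is not touched.

Step 2
Reactants: 4 (R)-2-(4-methylcyclohex-3-en-1-yl)prop-2-en-1-ol
Product: 5 (R)-2-(4-methylcyclohex-3-en-1-yl)allyl pivalate
Conditions: PivCl, pyridine, DMAP (cat.), CH2Cl2, 0 °C
Reagents that add atoms: pivaloyl chloride CC(C)(C)C(Cl)=O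
Why: Acylation gives a base-, Grignard- and heat-stable ester that cannot lactonise with later C3 alkoxides and is removed by the hydride of step 11.

Step 3
Reactants: 5 (R)-2-(4-methylcyclohex-3-en-1-yl)allyl pivalate
Product: 7 (R)-5,5-dimethoxy-2-methylidene-3-(3-oxobutyl)pentyl pivalate, via keto aldehyde 6 (not isolated)
Conditions: O3, CH2Cl2, −78 °C; Me2S; then HC(OMe)3, MeOH, PPTS (cat.), 0 °C
Reagents that add atoms: ozone [O-][O+]=O; trimethyl orthoformate COC(OC)OC; methanol CO
Why: Ozonolysis cleaves the electron-rich trisubstituted ring alkene in preference to the allylic-ester 1,1-disubstituted alkene, and acid-catalysed acetalisation masks the aldehyde (C3) but not the methyl ketone (C12).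

Step 4
Reactants: 7 (R)-5,5-dimethoxy-2-methylidene-3-(3-oxobutyl)pentyl pivalate
Product: 9 (R)-2-methylidene-5-oxo-3-[3-(triflyloxy)but-3-enyl]pentyl pivalate, via acetal triflate 8 (not isolated)
Conditions: KN(SiMe3)2, THF, −78 °C; PhNTf2; then 1 M HCl, THF, 25 °C
Reagents that add atoms: N-phenylbis(trifluoromethanesulfonimide) O=S(=O)(N(c1ccccc1)S(=O)(=O)C(F)(F)F)C(F)(F)F; water O
Why: Kinetic enolisation at the methyl group and O-triflation give the terminal enol triflate (C12=C20), and mild acetal hydrolysis then frees the C3 aldehyde.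

Step 5
Reactants: 9 (R)-2-methylidene-5-oxo-3-[3-(triflyloxy)but-3-enyl]pentyl pivalate; 10 isopropenylmagnesium bromide
Product: 11 (3R)-5-hydroxy-6-methyl-2-methylidene-3-[3-(triflyloxy)but-3-enyl]hept-6-enyl pivalate (carbinol epimers)
Conditions: THF, −78 °C
Reagents that add atoms: isopropenylmagnesium bromide CC(=C)[Mg]Br
Why: Grignard addition is selective for the aldehyde over the hindered pivalate and the enol triflate; the new carbinol configuration is irrelevant because it is erased in step 6.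

Step 6
Reactants: 11 (3R)-5-hydroxy-6-methyl-2-methylidene-3-[3-(triflyloxy)but-3-enyl]hept-6-enyl pivalate; 12 ethyl vinyl ether
Product: 14 (3R,5E)-6-methyl-2-methylidene-9-oxo-3-[3-(triflyloxy)but-3-enyl]non-5-enyl pivalate, via allyl vinyl ether 13 (not isolated)
Conditions: ethyl vinyl ether, Hg(OAc)2 (cat.), reflux; then PhMe, BHT, 110 °C
Reagents that add atoms: ethyl vinyl ether C=COCC
Why: Vinyl ether exchange and Claisen rearrangement through a chair transition state with the C2 chain equatorial give the (E)-C3=C4 trisubstituted alkene and the C7 aldehyde.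

Step 7
Reactants: 14 (3R,5E)-6-methyl-2-methylidene-9-oxo-3-[3-(triflyloxy)but-3-enyl]non-5-enyl pivalate; 10 isopropenylmagnesium bromide
Product: 15 (3R,5E)-9-hydroxy-6,10-dimethyl-2-methylidene-3-[3-(triflyloxy)but-3-enyl]undeca-5,10-dienyl pivalate (carbinol epimers)
Conditions: THF, −78 °C
Reagents that add atoms: isopropenylmagnesium bromide CC(=C)[Mg]Br
Why: Second chemoselective Grignard addition to the aldehyde; the carbinol configuration is again erased in the following rearrangement.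

Step 8
Reactants: 15 (3R,5E)-9-hydroxy-6,10-dimethyl-2-methylidene-3-[3-(triflyloxy)but-3-enyl]undeca-5,10-dienyl pivalate; 12 ethyl vinyl ether
Product: 17 (3R,5E,9E)-6,10-dimethyl-2-methylidene-13-oxo-3-[3-(triflyloxy)but-3-enyl]trideca-5,9-dienyl pivalate, via allyl vinyl ether 16 (not isolated)
Conditions: ethyl vinyl ether, Hg(OAc)2 (cat.), reflux; then PhMe, BHT, 110 °C
Reagents that add atoms: ethyl vinyl ether C=COCC
Why: Second Claisen rearrangement installs the (E)-C7=C8 alkene and the C11 aldehyde, completing the C20 seco chain.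

Step 9
Reactants: 17 (3R,5E,9E)-6,10-dimethyl-2-methylidene-13-oxo-3-[3-(triflyloxy)but-3-enyl]trideca-5,9-dienyl pivalate
Product: 18 (1R,3E,7E,11R)-11-hydroxycembra-3,7,12(20),15(17)-tetraen-16-yl pivalate
Conditions: CrCl2, NiCl2 (cat.), (S)-N-[2-(4-isopropyl-4,5-dihydrooxazol-2-yl)-6-methylphenyl]methanesulfonamide, Et3N, THF, 0.002 M, 25 °C
Reagents that add atoms: none
Why: Nozaki–Hiyama–Kishi macrocyclisation (zerovalent nickel inserts into the enol triflate, the alkenyl group passes to trivalent chromium and adds to the aldehyde) closes the 14-membered ring at C11–C12, with the chiral sulfonamide on chromium chosen to deliver the 11R carbinol.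

Step 10
Reactants: 18 (1R,3E,7E,11R)-11-hydroxycembra-3,7,12(20),15(17)-tetraen-16-yl pivalate
Product: 19 (1R,3E,7E,11R,12S)-12,20-epoxy-11-hydroxycembra-3,7,15(17)-trien-16-yl pivalate
Conditions: VO(acac)2 (cat.), t-BuOOH (1.1 eq), CH2Cl2, 0 °C
Reagents that add atoms: tert-butyl hydroperoxide CC(C)(C)OO
Why: Vanadium-catalysed hydroxyl-directed epoxidation touches only the allylic exo-methylene, and minimised A(1,2) strain (carbinol H eclipsing C13) gives the erythro epoxy alcohol, which fixes C12 relative to C11.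

Step 11
Reactants: 19 (1R,3E,7E,11R,12S)-12,20-epoxy-11-hydroxycembra-3,7,15(17)-trien-16-yl pivalate
Product: 20 (1R,3E,7E,11R,12R)-cembra-3,7,15(17)-triene-11,12,16-triol
Conditions: LiEt3BH (excess), THF, 0 to 25 °C
Reagents that add atoms: none
Why: Hydride opens the 2,2-disubstituted epoxide by SN2 attack at the CH2 (C20 becomes the methyl, C12–O retained, giving the 11R,12R diol) and cleaves the pivalate reductively in the same operation.

Step 12
Reactants: 20 (1R,3E,7E,11R,12R)-cembra-3,7,15(17)-triene-11,12,16-triol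
Product: 22 (1R,3E,7E,11R,12R)-11,12-dihydroxycembra-3,7,15(17)-trien-16-oic acid, via enal 21 (not isolated)
Conditions: 2,2,6,6-tetramethylpiperidin-1-oxyl (cat.), PhI(OAc)2, CH2Cl2, 25 °C; then NaClO2, NaH2PO4, 2-methyl-2-butene, t-BuOH/H2O
Reagents that add atoms: sodium chlorite [Na+].[O-]Cl=O
Why: Nitroxyl-catalysed oxidation is selective for the primary allylic alcohol over the secondary and tertiary ones, and Pinnick oxidation of the resulting enal gives the acrylic acid.

Step 13
Reactants: 22 (1R,3E,7E,11R,12R)-11,12-dihydroxycembra-3,7,15(17)-trien-16-oic acid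
Product: 24 (1R,3S,4R,7S,8R,11R,12R)-4,7-epoxy-8,11,12-trihydroxycembr-15(17)-en-16,3-olide, via diepoxy acid 23 (not isolated)
Conditions: 1,2:4,5-di-O-isopropylidene-β-D-erythro-hexo-2,3-diulopyranose (Shi ketone, 0.6 eq), KHSO5 (as 2KHSO5·KHSO4·K2SO4), K2CO3, Bu4NHSO4, MeCN/CH2(OMe)2/aq. Na2B4O7, 0 °C; then Cs2CO3, DMF, 60 °C
Reagents that add atoms: potassium peroxymonosulfate [K+].[O-]S(=O)(=O)OO
Why: Shi epoxidation of the two (E)-trisubstituted alkenes gives the (3R,4R,7R,8R)-diepoxide by reagent control (the acrylate is inert), after which an anionic epoxide-opening cascade runs: the carboxylate attacks C3 (6-exo, SN2 inversion to 3S), the released C4 alkoxide attacks C7 (5-exo, inversion to 7S), and C4 and C8 keep their oxygen, so the cis-oxolane and a six-membered lactone form together; under base the tertiary carbons C4, C8 and C12 are not attacked, so the free 11,12-diol does not interfere.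

Step 14
Reactants: 24 (1R,3S,4R,7S,8R,11R,12R)-4,7-epoxy-8,11,12-trihydroxycembr-15(17)-en-16,3-olide
Product: 25 3,11-bis-O-(tert-butyldimethylsilyl)querciformolide D
Conditions: NaN(SiMe3)2 (2.2 eq), THF, −40 to 0 °C; then TBSCl (2.5 eq), 0 °C
Reagents that add atoms: tert-butyldimethylsilyl chloride CC(C)(C)[Si](C)(C)Cl
Why: Proposed new method: the C12 alkoxide adds to the lactone carbonyl through a seven-membered tetrahedral intermediate and expels the less basic secondary C3 alkoxide, so the six- and seven-membered lactones equilibrate, and TBSCl silylates secondary alkoxides (C3, C11) far faster than tertiary ones (C8, C12), draining the equilibrium into the seven-membered lactone; the closest known chemistry is base-mediated acyl migration in polyols combined with selective silylation, and no stereocentre is touched.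

Step 15
Reactants: 25 3,11-bis-O-(tert-butyldimethylsilyl)querciformolide D
Product: 26 querciformolide D
Conditions: HF·pyridine, THF, 0 to 25 °C
Reagents that add atoms: none
Why: Fluoride-mediated cleavage of the two secondary silyl ethers leaves the α-methylene lactone and the tertiary alcohols untouched.

**Compound list**

1 | (R)-(+)-limonene | CC1=CC[C@@H](CC1)C(C)=C | starting material
2 | [2-((R)-4-methylcyclohex-3-en-1-yl)allyl]lithium | CC1=CC[C@@H](CC1)C(=C)C[Li] | intermediate
3 | dimethyl [2-((R)-4-methylcyclohex-3-en-1-yl)allyl]boronate | CC1=CC[C@@H](CC1)C(=C)CB(OC)OC | intermediate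
4 | (R)-2-(4-methylcyclohex-3-en-1-yl)prop-2-en-1-ol | CC1=CC[C@@H](CC1)C(=C)CO | intermediate
5 | (R)-2-(4-methylcyclohex-3-en-1-yl)allyl pivalate | CC1=CC[C@@H](CC1)C(=C)COC(=O)C(C)(C)C | intermediate
6 | (R)-2-methylidene-5-oxo-3-(3-oxobutyl)pentyl pivalate | CC(=O)CC[C@H](CC=O)C(=C)COC(=O)C(C)(C)C | intermediate
7 | (R)-5,5-dimethoxy-2-methylidene-3-(3-oxobutyl)pentyl pivalate | CC(=O)CC[C@H](CC(OC)OC)C(=C)COC(=O)C(C)(C)C | intermediate
8 | (R)-5,5-dimethoxy-2-methylidene-3-[3-(triflyloxy)but-3-enyl]pentyl pivalate | C=C(OS(=O)(=O)C(F)(F)F)CC[C@H](CC(OC)OC)C(=C)COC(=O)C(C)(C)C | intermediate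
9 | (R)-2-methylidene-5-oxo-3-[3-(triflyloxy)but-3-enyl]pentyl pivalate | C=C(OS(=O)(=O)C(F)(F)F)CC[C@H](CC=O)C(=C)COC(=O)C(C)(C)C | intermediate
10 | isopropenylmagnesium bromide | CC(=C)[Mg]Br | starting material
11 | (3R)-5-hydroxy-6-methyl-2-methylidene-3-[3-(triflyloxy)but-3-enyl]hept-6-enyl pivalate (carbinol epimers) | CC(=C)C(O)C[C@@H](CCC(=C)OS(=O)(=O)C(F)(F)F)C(=C)COC(=O)C(C)(C)C | intermediate
12 | ethyl vinyl ether | C=COCC | starting material
13 | (3R)-6-methyl-2-methylidene-3-[3-(triflyloxy)but-3-enyl]-5-(vinyloxy)hept-6-enyl pivalate | CC(=C)C(OC=C)C[C@@H](CCC(=C)OS(=O)(=O)C(F)(F)F)C(=C)COC(=O)C(C)(C)C | intermediate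
14 | (3R,5E)-6-methyl-2-methylidene-9-oxo-3-[3-(triflyloxy)but-3-enyl]non-5-enyl pivalate | O=CCC/C(C)=C/C[C@@H](CCC(=C)OS(=O)(=O)C(F)(F)F)C(=C)COC(=O)C(C)(C)C | intermediate
15 | (3R,5E)-9-hydroxy-6,10-dimethyl-2-methylidene-3-[3-(triflyloxy)but-3-enyl]undeca-5,10-dienyl pivalate (carbinol epimers) | CC(=C)C(O)CC/C(C)=C/C[C@@H](CCC(=C)OS(=O)(=O)C(F)(F)F)C(=C)COC(=O)C(C)(C)C | intermediate
16 | (3R,5E)-6,10-dimethyl-2-methylidene-3-[3-(triflyloxy)but-3-enyl]-9-(vinyloxy)undeca-5,10-dienyl pivalate | CC(=C)C(OC=C)CC/C(C)=C/C[C@@H](CCC(=C)OS(=O)(=O)C(F)(F)F)C(=C)COC(=O)C(C)(C)C | intermediate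
17 | (3R,5E,9E)-6,10-dimethyl-2-methylidene-13-oxo-3-[3-(triflyloxy)but-3-enyl]trideca-5,9-dienyl pivalate | O=CCC/C(C)=C/CC/C(C)=C/C[C@@H](CCC(=C)OS(=O)(=O)C(F)(F)F)C(=C)COC(=O)C(C)(C)C | intermediate
18 | (1R,3E,7E,11R)-11-hydroxycembra-3,7,12(20),15(17)-tetraen-16-yl pivalate | O[C@@H]1CC/C(C)=C/CC/C(C)=C/C[C@@H](CCC1=C)C(=C)COC(=O)C(C)(C)C | intermediate
19 | (1R,3E,7E,11R,12S)-12,20-epoxy-11-hydroxycembra-3,7,15(17)-trien-16-yl pivalate | O[C@@H]1CC/C(C)=C/CC/C(C)=C/C[C@@H](CC[C@]12CO2)C(=C)COC(=O)C(C)(C)C | intermediate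
20 | (1R,3E,7E,11R,12R)-cembra-3,7,15(17)-triene-11,12,16-triol | O[C@@H]1CC/C(C)=C/CC/C(C)=C/C[C@@H](CC[C@@]1(C)O)C(=C)CO | intermediate
21 | (1R,3E,7E,11R,12R)-11,12-dihydroxycembra-3,7,15(17)-trien-16-al | O[C@@H]1CC/C(C)=C/CC/C(C)=C/C[C@@H](CC[C@@]1(C)O)C(=C)C=O | intermediate
22 | (1R,3E,7E,11R,12R)-11,12-dihydroxycembra-3,7,15(17)-trien-16-oic acid | O[C@@H]1CC/C(C)=C/CC/C(C)=C/C[C@@H](CC[C@@]1(C)O)C(=C)C(O)=O | intermediate
23 | (1R,3R,4R,7R,8R,11R,12R)-3,4:7,8-diepoxy-11,12-dihydroxycembr-15(17)-en-16-oic acid | O[C@@H]1CC[C@@]2(C)O[C@@H]2CC[C@@]3(C)O[C@@H]3C[C@@H](CC[C@@]1(C)O)C(=C)C(O)=O | intermediate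
24 | (1R,3S,4R,7S,8R,11R,12R)-4,7-epoxy-8,11,12-trihydroxycembr-15(17)-en-16,3-olide | C=C1C(=O)O[C@H]2C[C@H]1CC[C@@](C)(O)[C@H](O)CC[C@@](C)(O)[C@@H]1CC[C@@]2(C)O1 | intermediate
25 | 3,11-bis-O-(tert-butyldimethylsilyl)querciformolide D | C=C1C(=O)O[C@]2(C)CC[C@@H]1C[C@H](O[Si](C)(C)C(C)(C)C)[C@@]1(C)CC[C@H](O1)[C@](C)(O)CC[C@H]2O[Si](C)(C)C(C)(C)C | intermediate
26 | querciformolide D | C=C1C(=O)O[C@]2(C)CC[C@@H]1C[C@H](O)[C@@]1(C)CC[C@H](O1)[C@](C)(O)CC[C@H]2O | target

**Step count and risks**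

Total: 15 steps; longest linear sequence: 15 steps from (R)-limonene.

The three steps most likely to fail are 9, 13 and 14.

Step 9 may give poor control at C11 in a 14-membered closure. The fallback sets out from 17 and comes back at 18, and sets C11 by ketone reduction instead of by the C–C coupling. Cyclise 17 with CrCl2/NiCl2 in DMSO without ligand to the C11-epimeric macrocyclic alcohols F1, oxidise with Dess–Martin periodinane to the 12-methylene-11-ketone F2, and reduce with (S)-2-methyl-CBS-oxazaborolidine and BH3·SMe2, which delivers 18.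

Step 13 may suffer from poor facial control of the epoxidation on the macrocyclic acid or from a sluggish carboxylate opening. The fallback sets out from 22 and comes back at 26, and reverses the ring order with an acid-triggered opening. Silylate C11–OH (TBSCl, imidazole; K2CO3/MeOH to cleave the silyl ester) to the 11-O-TBS hydroxy acid F3. Close the seven-membered lactone on the tertiary C12–OH (2,4,6-trichlorobenzoyl chloride, Et3N, DMAP) to the diene lactone F4. Epoxidise with the Shi ketone to the diepoxy lactone F5. Treat with BF3·OEt2 and then water: the lactone carbonyl oxygen opens C3, the C4 oxygen closes on C7, and hydrolysis of the resulting orthoester cation should keep the ester on the more hindered tertiary oxygen, giving 11-O-TBS querciformolide D F6. HF·pyridine then gives 26.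

Step 14 may leave the six-membered lactone favoured, or the alkoxides may attack the acrylate. The fallback sets out from 24 and comes back at 25, replacing the acyl shift by hydrolysis and relactonisation. Saponify 24 with LiOH to the tetraol acid F7, silylate the two secondary hydroxyls (TBSCl, imidazole, DMF; K2CO3/MeOH) to the bis-silyl hydroxy acid F8, and lactonise onto the tertiary C12–OH under Yamaguchi conditions to reach 25.

**Further compounds**

F1 | step 9 | (1R,3E,7E,11RS)-11-hydroxycembra-3,7,12(20),15(17)-tetraen-16-yl pivalate | OC1CC/C(C)=C/CC/C(C)=C/C[C@@H](CCC1=C)C(=C)COC(=O)C(C)(C)C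
F2 | step 9 | (1R,3E,7E)-11-oxocembra-3,7,12(20),15(17)-tetraen-16-yl pivalate | O=C1CC/C(C)=C/CC/C(C)=C/C[C@@H](CCC1=C)C(=C)COC(=O)C(C)(C)C
F3 | step 13 | (1R,3E,7E,11R,12R)-11-(tert-butyldimethylsilyloxy)-12-hydroxycembra-3,7,15(17)-trien-16-oic acid | CC(C)(C)[Si](C)(C)O[C@@H]1CC/C(C)=C/CC/C(C)=C/C[C@@H](CC[C@@]1(C)O)C(=C)C(O)=O
F4 | step 13 | (1R,3E,7E,11R,12R)-11-(tert-butyldimethylsilyloxy)cembra-3,7,15(17)-trien-16,12-olide | C=C1C(=O)O[C@]2(C)CC[C@@H]1C/C=C(\C)CC/C=C(\C)CC[C@H]2O[Si](C)(C)C(C)(C)C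
F5 | step 13 | (1R,3R,4R,7R,8R,11R,12R)-3,4:7,8-diepoxy-11-(tert-butyldimethylsilyloxy)cembr-15(17)-en-16,12-olide | C=C1C(=O)O[C@]2(C)CC[C@@H]1C[C@H]3O[C@]3(C)CC[C@H]4O[C@]4(C)CC[C@H]2O[Si](C)(C)C(C)(C)C
F6 | step 13 | 11-O-(tert-butyldimethylsilyl)querciformolide D | C=C1C(=O)O[C@]2(C)CC[C@@H]1C[C@H](O)[C@@]1(C)CC[C@H](O1)[C@](C)(O)CC[C@H]2O[Si](C)(C)C(C)(C)C
F7 | step 14 | (1R,3S,4R,7S,8R,11R,12R)-4,7-epoxy-3,8,11,12-tetrahydroxycembr-15(17)-en-16-oic acid | OC(=O)C(=C)[C@H]1C[C@H](O)[C@@]2(C)CC[C@H](O2)[C@](C)(O)CC[C@@H](O)[C@](C)(O)CC1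
F8 | step 14 | (1R,3S,4R,7S,8R,11R,12R)-3,11-bis(tert-butyldimethylsilyloxy)-4,7-epoxy-8,12-dihydroxycembr-15(17)-en-16-oic acid | OC(=O)C(=C)[C@H]1C[C@H](O[Si](C)(C)C(C)(C)C)[C@@]2(C)CC[C@H](O2)[C@](C)(O)CC[C@@H](O[Si](C)(C)C(C)(C)C)[C@](C)(O)CC1
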